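**Retrosynthetic overview**

1. Locants: C1 = angular carbon (CH3), C4 = tertiary carbinol (isopropyl), C5 = ring-fusion CH, C6 = ester carbinol, C7 = CH2, C8 = C(CH3)=, C9 = CH=, C10 = C=O; ring A = cyclopentane, ring B = cycloheptenone. The ester is made last, by acylating the secondary C6–OH of diol 17.
2. 17 comes from Tamao oxidation of oxasilolane 16, and 16 from a silicon-tethered radical relay on cyclopentane 13. The C6–C7 unit is a vinyl group on silicon bound to the C4 oxygen; one operation makes C5–C6 and C7–C8 and closes ring B.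
3. Enabling feature: the 1,3-dioxygen array O–C4–C5–C6–O across the ring-fusion carbon C5 (tertiary OH on ring A, ester oxygen on ring B) allows a temporary O4–Si–C6 link. The β-methyl enone C8=C9–C10=O of ring B is the retron of radical addition to a but-2-ynoyl group on C1.
4. 13 comes from cyclopentane-1,3-dione: Nozaki–Hiyama–Kishi coupling with but-2-ynal, catalytic asymmetric conjugate methylation (C1), then stereochemical relay C1 → C5 (selenenylation) → C4 (isopropyl addition).
5. Ring order: ring A from step 1; the temporary oxasilolane and ring B together in step 10; the oxasilolane is excised in step 11.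

Key step: step 10

Remark: compounds 4–10 carry an uncontrolled carbinol centre in the side chain (written without configuration); it serves only as a bulky handle and is erased in step 8. "β" means the face of ring A that carries the C1 methyl group.

**Route**

Step 1
Reactants: 1 cyclopentane-1,3-dione
Product: 2 3-iodocyclopent-2-en-1-one
Conditions: PPh3, I2, Et3N, MeCN, rt then reflux
Reagents that add atoms: iodine, II
Why: The enol of the 1,3-diketone is activated as an oxyphosphonium salt and replaced by iodide in an addition–elimination, the known conversion of cyclic 1,3-diketones into β-iodo enones.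

Step 2
Reactants: 2 3-iodocyclopent-2-en-1-one; 3 but-2-ynal
Product: 4 3-(1-hydroxybut-2-yn-1-yl)cyclopent-2-en-1-one (racemic)
Conditions: CrCl2 (excess), NiCl2 (cat.), DMF, rt
Reagents that add atoms: none
Why: In this Nozaki–Hiyama–Kishi coupling the alkenylchromium species from the β-iodo enone should add only to the aldehyde and leave the ring ketone alone; the new carbinol centre needs no control because it later becomes the C10 carbonyl.

Step 3
Reactants: 4 3-(1-hydroxybut-2-yn-1-yl)cyclopent-2-en-1-one
Product: 5 3-[1-(tert-butyldimethylsilyloxy)but-2-yn-1-yl]cyclopent-2-en-1-one (racemic)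
Conditions: TBSCl, imidazole, DMF, rt
Reagents that add atoms: tert-butyldimethylsilyl chloride, CC(C)(C)[Si](C)(C)Cl
Why: Standard O-silylation masks the alcohol and turns the side chain into the bulky group that later directs the chemistry at C5.

Step 4
Reactants: 5 3-[1-(tert-butyldimethylsilyloxy)but-2-yn-1-yl]cyclopent-2-en-1-one
Product: 7 1-(trimethylsilyloxy)-3-methyl-3-[1-(tert-butyldimethylsilyloxy)but-2-yn-1-yl]cyclopent-1-ene (quaternary carbon as in the SMILES; two carbinol epimers), via aluminium enolate 6 (not isolated)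
Conditions: Me3Al, copper thiophene-2-carboxylate CuO2CC4H3S (5 mol %), chiral BINOL-derived phosphoramidite (10 mol %), Et2O, −30 °C; then TMSOTf, −30 to 0 °C
Reagents that add atoms: trimethylaluminium, C[Al](C)C; trimethylsilyl trifluoromethanesulfonate, C[Si](C)(C)OS(=O)(=O)C(F)(F)F
Why: Copper-catalysed asymmetric conjugate addition of Me3Al to a β-substituted cyclopentenone should set the quaternary carbon C1 under ligand control (the ligand antipode that gives the drawn configuration is used), and O-silylation of the aluminium enolate fixes the enol double bond towards C5.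

Step 5
Reactants: 7 1-(trimethylsilyloxy)-3-methyl-3-[1-(tert-butyldimethylsilyloxy)but-2-yn-1-yl]cyclopent-1-ene
Product: 8 3-methyl-2-(phenylselanyl)-3-[1-(tert-butyldimethylsilyloxy)but-2-yn-1-yl]cyclopentan-1-one (PhSe cis to CH3)
Conditions: PhSeCl, CH2Cl2, −78 °C
Reagents that add atoms: benzeneselenenyl chloride, Cl[Se]c1ccccc1
Why: Electrophilic selenenylation of the silyl enol ether occurs only at C5 and should take place anti to the bulky silyloxybutynyl arm on the neighbouring quaternary carbon, so PhSe ends on the β face.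

Step 6
Reactants: 8 3-methyl-2-(phenylselanyl)-3-[1-(tert-butyldimethylsilyloxy)but-2-yn-1-yl]cyclopentan-1-one
Product: 9 3-methyl-1-(propan-2-yl)-2-(phenylselanyl)-3-[1-(tert-butyldimethylsilyloxy)but-2-yn-1-yl]cyclopentan-1-ol (OH and PhSe and CH3 all β)
Conditions: iPrMgCl, CeCl3 (anhydrous), THF, −78 °C
Reagents that add atoms: isopropylmagnesium chloride, CC(C)[Mg]Cl
Why: Organocerium addition to the ketone (chosen to suppress enolisation and hydride transfer) should occur anti to the adjacent C–Se bond by steric approach control, which places the isopropyl group on the α face and the C4 hydroxyl on the β face.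

Step 7
Reactants: 9 3-methyl-1-(propan-2-yl)-2-(phenylselanyl)-3-[1-(tert-butyldimethylsilyloxy)but-2-yn-1-yl]cyclopentan-1-ol
Product: 10 3-(1-hydroxybut-2-yn-1-yl)-3-methyl-1-(propan-2-yl)-2-(phenylselanyl)cyclopentan-1-ol
Conditions: TBAF, THF, 0 °C to rt
Reagents that add atoms: none
Why: Fluoride cleaves the silyl ether, and the cis-β-hydroxy selenide cannot undergo anti elimination and should survive.

Step 8
Reactants: 10 3-(1-hydroxybut-2-yn-1-yl)-3-methyl-1-(propan-2-yl)-2-(phenylselanyl)cyclopentan-1-ol
Product: 11 1-[3-hydroxy-1-methyl-3-(propan-2-yl)-2-(phenylselanyl)cyclopentyl]but-2-yn-1-one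
Conditions: MnO2 (activated, excess), CH2Cl2, rt
Reagents that add atoms: none
Why: MnO2 oxidises only the propargylic alcohol (the tertiary alcohol and the selenide are inert to it), so both carbinol epimers converge on one ynone.

Step 9
Reactants: 11 1-[3-hydroxy-1-methyl-3-(propan-2-yl)-2-(phenylselanyl)cyclopentyl]but-2-yn-1-one; 12 chloro(dimethyl)vinylsilane
Product: 13 1-[3-(dimethylvinylsilyloxy)-1-methyl-3-(propan-2-yl)-2-(phenylselanyl)cyclopentyl]but-2-yn-1-one
Conditions: Et3N, DMAP (cat.), CH2Cl2, 0 °C to rt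
Reagents that add atoms: none
Why: O-silylation of the tertiary alcohol with a small dimethylsilyl chloride attaches the two-carbon unit C6–C7 to the C4 oxygen on the β face.

Step 10
Reactants: 13 1-[3-(dimethylvinylsilyloxy)-1-methyl-3-(propan-2-yl)-2-(phenylselanyl)cyclopentyl]but-2-yn-1-one
Product: 16 tricyclic oxasilolane-fused enone (O4–Si(CH3)2–C6 bridge; rings A and B trans-fused), via C5 cyclopentyl radical 14 (not isolated), via C7 primary radical 15 (not isolated)
Conditions: Bu3SnH (1.3 equiv) and AIBN (0.2 equiv) by syringe pump over 6 h, C6H6 (0.005 M), 80 °C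
Reagents that add atoms: none
Why: Proposed new method: Bu3Sn• abstracts PhSe from C5; the planar radical 14 adds 5-exo-trig to the silicon-bound vinyl carbon, so the new C5–C6 bond is delivered on the face of the C4 oxygen and therefore anti to the butynoyl arm, which fixes the trans ring fusion; the primary β-silyl radical 15 then adds 7-endo-dig to the β-carbon C8 of the ynone and the vinyl radical is reduced by Bu3SnH to the cis enone. The closest known reaction types are the 5-exo cyclisation of vinylsilyl ethers of β-phenylselanyl alcohols (followed by Tamao oxidation) and endo-selective radical additions to ynones; the new element is that the 5-exo radical is intercepted by a second ring closure. Stereocentres: C5 is set by the tether (delivery syn to O4), and C6 by the exo, convex-face orientation of the CH2• group in the cis-fused bicycle, which is also the orientation that points toward the acyl arm. Selectivities needed: 14 must prefer the vinylsilane (5-exo) over the ynone (5-endo-dig or 4-exo, both disfavoured); 15 must attack C8 and not C9 (a nucleophilic alkyl radical on the β-carbon of an ynone); and 15 must cyclise before it is reduced or rearranges to the 6-endo silyl radical, hence slow addition of Bu3SnH at high dilution (addition of Bu3Sn• to the ynone is reversible).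

Step 11
Reactants: 16 tricyclic oxasilolane-fused enone
Product: 17 (1S,4R,5S,6S)-4,6-dihydroxy diol (overview locants: 1-CH3; 4-OH and 4-isopropyl; 6-OH; 8-CH3; C8=C9; C10=O)
Conditions: H2O2 (30 % aq.), KF, KHCO3, THF/MeOH, rt
Reagents that add atoms: hydrogen peroxide, OO
Why: Tamao oxidation of the alkoxysilane converts C6–Si into C6–OH with retention and frees the C4 hydroxyl, while the hindered β,β-disubstituted enone should be slow to epoxidise under bicarbonate buffering.

Step 12
Reactants: 17 (1S,4R,5S,6S)-4,6-dihydroxy diol; 18 3,4,5-trimethoxybenzoyl chloride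
Product: 19 target, the (1S,4R,5S,6S) C6 3,4,5-trimethoxybenzoate (overview locants)
Conditions: Et3N, DMAP (cat.), CH2Cl2, 0 °C
Reagents that add atoms: none
Why: Acylation should occur only at the secondary C6 hydroxyl (the tertiary C4 hydroxyl is inert), and the mild base at low temperature avoids elimination of the ester through deprotonation at C7.

**Compound list**

1 | cyclopentane-1,3-dione | O=C1CCC(=O)C1 | starting material
2 | 3-iodocyclopent-2-en-1-one | O=C1CCC(I)=C1 | intermediate
3 | but-2-ynal | CC#CC=O | starting material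
4 | 3-(1-hydroxybut-2-yn-1-yl)cyclopent-2-en-1-one (racemic) | CC#CC(O)C1=CC(=O)CC1 | intermediate
5 | 3-[1-(tert-butyldimethylsilyloxy)but-2-yn-1-yl]cyclopent-2-en-1-one (racemic) | CC#CC(O[Si](C)(C)C(C)(C)C)C1=CC(=O)CC1 | intermediate
6 | dimethylaluminium enolate of 3-methyl-3-[1-(tert-butyldimethylsilyloxy)but-2-yn-1-yl]cyclopentanone | CC#CC(O[Si](C)(C)C(C)(C)C)[C@@]1(C)CCC(O[Al](C)C)=C1 | intermediate
7 | 1-(trimethylsilyloxy)-3-methyl-3-[1-(tert-butyldimethylsilyloxy)but-2-yn-1-yl]cyclopent-1-ene | CC#CC(O[Si](C)(C)C(C)(C)C)[C@@]1(C)CCC(O[Si](C)(C)C)=C1 | intermediate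
8 | 3-methyl-2-(phenylselanyl)-3-[1-(tert-butyldimethylsilyloxy)but-2-yn-1-yl]cyclopentan-1-one, PhSe cis to CH3 | CC#CC(O[Si](C)(C)C(C)(C)C)[C@@]1(C)CCC(=O)[C@@H]1[Se]c2ccccc2 | intermediate
9 | 3-methyl-1-(propan-2-yl)-2-(phenylselanyl)-3-[1-(tert-butyldimethylsilyloxy)but-2-yn-1-yl]cyclopentan-1-ol, OH/PhSe/CH3 all β | CC#CC(O[Si](C)(C)C(C)(C)C)[C@@]1(C)CC[C@@](O)(C(C)C)[C@@H]1[Se]c2ccccc2 | intermediate
10 | 3-(1-hydroxybut-2-yn-1-yl)-3-methyl-1-(propan-2-yl)-2-(phenylselanyl)cyclopentan-1-ol | CC#CC(O)[C@@]1(C)CC[C@@](O)(C(C)C)[C@@H]1[Se]c2ccccc2 | intermediate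
11 | 1-[3-hydroxy-1-methyl-3-(propan-2-yl)-2-(phenylselanyl)cyclopentyl]but-2-yn-1-one | CC#CC(=O)[C@@]1(C)CC[C@@](O)(C(C)C)[C@@H]1[Se]c2ccccc2 | intermediate
12 | chloro(dimethyl)vinylsilane | C=C[Si](C)(C)Cl | starting material
13 | 1-[3-(dimethylvinylsilyloxy)-1-methyl-3-(propan-2-yl)-2-(phenylselanyl)cyclopentyl]but-2-yn-1-one | CC#CC(=O)[C@@]1(C)CC[C@@](O[Si](C)(C)C=C)(C(C)C)[C@@H]1[Se]c2ccccc2 | intermediate
14 | C5 cyclopentyl radical formed from 13 by loss of PhSe | CC#CC(=O)[C@@]1(C)CC[C@@](O[Si](C)(C)C=C)(C(C)C)[CH]1 | intermediate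
15 | C7 primary radical on the cis-fused oxasilolane | CC#CC(=O)[C@@]1(C)CC[C@]2(C(C)C)O[Si](C)(C)[C@@H]([CH2])[C@H]12 | intermediate
16 | tricyclic oxasilolane-fused enone (O4–Si(CH3)2–C6 bridge, rings A and B trans-fused) | CC1=CC(=O)[C@@]2(C)CC[C@]3(C(C)C)O[Si](C)(C)[C@@H](C1)[C@H]23 | intermediate
17 | (1S,4R,5S,6S)-4,6-dihydroxy diol, the target without its acyl group | O[C@H]1CC(C)=CC(=O)[C@@]2(C)CC[C@@](O)(C(C)C)[C@H]12 | intermediate
18 | 3,4,5-trimethoxybenzoyl chloride | COc1cc(C(Cl)=O)cc(OC)c1OC | starting material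
19 | target, (1S,4R,5S,6S) C6 3,4,5-trimethoxybenzoate | COc1cc(C(=O)O[C@H]2CC(C)=CC(=O)[C@@]3(C)CC[C@@](O)(C(C)C)[C@H]23)cc(OC)c1OC | target

**Step count and risks**

Total step count: 12. Longest linear sequence: 12 steps (from cyclopentane-1,3-dione).

Steps most likely to fail:

1. Step 10 (Proposed new method). The primary radical may be reduced, or may ring-expand to the 6-endo silyl radical, before it reaches the ynone; the 7-endo-dig closure may also be slowed by strain. Fallback, from 7 back to 17, makes the two bonds in separate, precedented steps. Silyl enol ether 7 and 2-(phenylselanyl)acetaldehyde undergo a Mukaiyama aldol reaction (BF3·OEt2, CH2Cl2, −78 °C); this forms C5–C6 intermolecularly, anti to the bulky arm, and gives the β-hydroxy ketone F1 (C6 epimers separated). iPrMgCl/CeCl3 adds to the ring ketone anti to the new C5 substituent and gives the diol F2. TBAF gives the triol F3, and MnO2 oxidises only the propargylic alcohol to the ynone F4. Bu3SnH/AIBN at high dilution then generates the C7 radical from the selenide and closes ring B by 7-endo-dig addition to C8, giving 17.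

2. Step 6. Enolisation, hydride transfer from the isopropyl reagent, attack at selenium, or poor facial selectivity may defeat the carbonyl addition. Fallback, from 7 back to 16, brings in the isopropyl group by cross-coupling and the C4 oxygen by dihydroxylation. MeLi then PhNTf2 convert 7 into the enol triflate F5. Iron-catalysed coupling with iPrMgCl (Fe(C5H7O2)3 cat., THF/NMP) gives the 1-isopropylcyclopentene F6. OsO4 (cat.)/N-methylmorpholine N-oxide dihydroxylates the face anti to the bulky arm and gives the cis-diol F7, with both hydroxyls β. PhOC(S)Cl/pyridine derivatises only the secondary hydroxyl, giving the thionocarbonate F8. HF·pyridine gives the propargylic alcohol F9, MnO2 the ynone F10, and 12 with Et3N/DMAP the vinylsilyl ether F11. Under the conditions of step 10 the thionocarbonate serves as the C5 radical source and leads to 16.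

3. Step 4. The conjugate addition at the hindered β-carbon may be slow or poorly enantioselective. Fallback, from 5 back to 7, delivers the methyl group as a cyclopropane methylene. Oxazaborolidine-catalysed (CBS) reduction of the ring ketone with BH3·SMe2 gives the allylic alcohol F12. Hydroxyl-directed Simmons–Smith cyclopropanation (Zn–Cu couple, CH2I2) adds CH2 syn to the hydroxyl and gives the bicyclic carbinol F13. Dess–Martin oxidation gives the cyclopropyl ketone F14. SmI2 with t-BuOH cleaves the exocyclic cyclopropane bond that overlaps with the carbonyl; trapping the enolate with TMSCl/Et3N returns 7.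

**Further compounds**

F1 | step 10 | 2-[1-hydroxy-2-(phenylselanyl)ethyl]-3-methyl-3-[1-(tert-butyldimethylsilyloxy)but-2-yn-1-yl]cyclopentan-1-one | CC#CC(O[Si](C)(C)C(C)(C)C)[C@@]1(C)CCC(=O)[C@@H]1[C@@H](O)C[Se]c2ccccc2
F2 | step 10 | 2-[1-hydroxy-2-(phenylselanyl)ethyl]-3-methyl-1-(propan-2-yl)-3-[1-(tert-butyldimethylsilyloxy)but-2-yn-1-yl]cyclopentan-1-ol | CC#CC(O[Si](C)(C)C(C)(C)C)[C@@]1(C)CC[C@@](O)(C(C)C)[C@@H]1[C@@H](O)C[Se]c2ccccc2
F3 | step 10 | 3-(1-hydroxybut-2-yn-1-yl)-2-[1-hydroxy-2-(phenylselanyl)ethyl]-3-methyl-1-(propan-2-yl)cyclopentan-1-ol | CC#CC(O)[C@@]1(C)CC[C@@](O)(C(C)C)[C@@H]1[C@@H](O)C[Se]c2ccccc2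
F4 | step 10 | 1-{3-hydroxy-2-[1-hydroxy-2-(phenylselanyl)ethyl]-1-methyl-3-(propan-2-yl)cyclopentyl}but-2-yn-1-one | CC#CC(=O)[C@@]1(C)CC[C@@](O)(C(C)C)[C@@H]1[C@@H](O)C[Se]c2ccccc2
F5 | step 6 | 3-methyl-3-[1-(tert-butyldimethylsilyloxy)but-2-yn-1-yl]cyclopent-1-en-1-yl trifluoromethanesulfonate | CC#CC(O[Si](C)(C)C(C)(C)C)[C@@]1(C)CCC(OS(=O)(=O)C(F)(F)F)=C1
F6 | step 6 | 3-methyl-1-(propan-2-yl)-3-[1-(tert-butyldimethylsilyloxy)but-2-yn-1-yl]cyclopent-1-ene | CC#CC(O[Si](C)(C)C(C)(C)C)[C@@]1(C)CCC(C(C)C)=C1
F7 | step 6 | 3-methyl-1-(propan-2-yl)-3-[1-(tert-butyldimethylsilyloxy)but-2-yn-1-yl]cyclopentane-1,2-diol, both OH β | CC#CC(O[Si](C)(C)C(C)(C)C)[C@@]1(C)CC[C@@](O)(C(C)C)[C@@H]1O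
F8 | step 6 | O-phenyl thionocarbonate of F7 at the secondary hydroxyl | CC#CC(O[Si](C)(C)C(C)(C)C)[C@@]1(C)CC[C@@](O)(C(C)C)[C@@H]1OC(=S)Oc2ccccc2
F9 | step 6 | desilylated thionocarbonate (free propargylic alcohol) | CC#CC(O)[C@@]1(C)CC[C@@](O)(C(C)C)[C@@H]1OC(=S)Oc2ccccc2
F10 | step 6 | ynone thionocarbonate | CC#CC(=O)[C@@]1(C)CC[C@@](O)(C(C)C)[C@@H]1OC(=S)Oc2ccccc2
F11 | step 6 | dimethylvinylsilyl ether of F10 | CC#CC(=O)[C@@]1(C)CC[C@@](O[Si](C)(C)C=C)(C(C)C)[C@@H]1OC(=S)Oc2ccccc2
F12 | step 4 | 3-[1-(tert-butyldimethylsilyloxy)but-2-yn-1-yl]cyclopent-2-en-1-ol, ring carbinol as in the SMILES | CC#CC(O[Si](C)(C)C(C)(C)C)C1=C[C@@H](O)CC1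
F13 | step 4 | 5-[1-(tert-butyldimethylsilyloxy)but-2-yn-1-yl]bicyclo[3.1.0]hexan-2-ol, CH2 syn to OH | CC#CC(O[Si](C)(C)C(C)(C)C)[C@]12C[C@H]1[C@@H](O)CC2
F14 | step 4 | 5-[1-(tert-butyldimethylsilyloxy)but-2-yn-1-yl]bicyclo[3.1.0]hexan-2-one | CC#CC(O[Si](C)(C)C(C)(C)C)[C@]12C[C@H]1C(=O)CC2
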